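In a one-step world of first order the electrophile falls along a straight line in logarithms. L, the natural logarithm of charged over remaining electrophile, grows in proportion to time, and a rate law shows up as a slope. We want the part reacted in winter, dusk and spring, which differ from two earlier runs in c(free base) and are taken to a later time.

| flask | electrophile | free base | protonated nucleophile | protic impurity | remark | time |
|---|---|---|---|---|---|---|
| green | 0.020 M | 0.025 M | 0.019 M | 0.020 M | run made earlier |  |
| grey | 0.020 M | 0.055 M | 0.019 M | 0.020 M | run made earlier |  |
| winter | 0.020 M | 0.0200 M | 0.0190 M | 0.0200 M |  | 20 h |
| dusk | 0.020 M | 0.0300 M | 0.0190 M | 0.0200 M |  | 20 h |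
| spring | 0.020 M | 0.0450 M | 0.0190 M | 0.0200 M |  | 20 h |

- green (time / h: electrophile / %, product / %): 4.00: 90, 12; 8.00: 85, 13; 10.0: 81, 16; 15.0: 75, 27
- grey (time / h: electrophile / %, product / %): 1.00: 96, 5; 2.50: 90, 9; 6.00: 82, 18; 15.0: 68, 34

(scatter of a reading: 2 percentage points)

- a reading or a percentage of product counts all its forms, free or not

1. part of the electrophile that has reacted at the end, winter
2. part of the electrophile that has reacted at the end, dusk
3. part of the electrophile that has reacted at the end, spring
4. what raising the concentration of free base from its lowest to its highest value here does to the part of the electrophile that has reacted (changes below 5 percentage points count as none) (no change / it rises / it falls)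

At 15.0 h the green run reads L = 0.288 and the grey run 0.386. From green to grey, c(free base) climbs 0.342 of a power of ten, and L climbs 0.127. Their ratio, 0.372, is the free-base exponent: powers of ten of L gained per power of ten of c(free base). We stretch green's L in proportion to time up to 20 h. Then we multiply it by the ratio of c(free base) to green's, raised to this exponent. The part reacted is one minus exp(−L). That gives 29.7% for winter, 33.7% for dusk and 38.0% for spring.

The weak link is the proportion to time. Grey's L per hour reads 0.0421 h⁻¹ at 2.50 h but 0.0257 h⁻¹ at 15.0 h, so the line bends. We treat time like the base, in powers of ten. L gains 0.724 of a power of ten per power of ten of time in grey and 0.760 in green. With their mean, 0.742, we commit to winter 27.9%, dusk 31.7% and spring 35.8%. The gap from winter to spring is 7.8 percentage points, above the mark of 5 points, so we say it rises.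

The forecast differs from us, with 15%, 37% and 41%, and its trend is that it rises, on the ground: “Winter has no excess base, so it should be much slower”. The flask gives 24.3%, 29.6% and 33.6%; it rises, by 9.3 points.

    electrophile + nucleophile ⇌ acid set free + product (K = 8.60, k = 16.3 M⁻¹ h⁻¹)
    nucleophile + acid set free ⇌ protonated nucleophile, settled at all times (K = 20900 M⁻¹)
    acid set free + free base ⇌ salt of the base (K = 87000 M⁻¹, k = 234 M⁻¹ h⁻¹)
    nucleophile + protic impurity → quenched reagent (k = 32.8 M⁻¹ h⁻¹)
    crystals ⇌ product, rate k5*(cs5 - [product]) while solid is left; crystals form when [product] > cs5 (solubility = 14.0 mM, k = 1.57 h⁻¹)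

The rise from winter to spring is due mainly to the difference in c(free base). Part of the way it acts is the path from acid set free and free base to salt of the base. With that path taken away, spring reacts 6.66% instead of 33.6%, and winter reacts 6.66%, so the gap closes. Starting from winter's result, the free-base exponent puts spring at 31.3%, against 33.6% in the flask. Starting from dusk's result, it puts a flask like dusk but with 0.075 M of free base at 39.0%. That flask gives 35.5%.

(The numbers in the tables were computed on assumed constants, noise included.)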